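The key bond is cut between the benzylic carbon C1′ of the pentadecenyl chain and ring carbon C6 of the 2,4-dihydroxybenzoic acid ring. C6 is treated as the third, hidden oxygen position of symmetric 2,4,6-trihydroxybenzoic acid: once two hydroxyls are silylated, the remaining ester-chelated ortho hydroxyl becomes an aryl triflate. A B-alkyl Suzuki–Miyaura coupling joins this triflate to the 9-BBN adduct of (6R,7Z)-pentadeca-7,14-dien-6-yl acetate, a terminal alkene that already carries the stereocentre (from (R)-oct-1-yn-3-ol) and the Z-olefin. One fluoride treatment then frees both phenols and the acid while the acetate stays.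

Key step: step 7

Remark on the chemistry: the acetoxy-bearing carbon of the target is read as R (O > alkenyl C > pentyl C > H) and the olefin as Z. The side chain is numbered from the benzylic carbon (C1′), so the target is 2-[(8Z,10R)-10-acetoxypentadec-8-en-1-yl]-4,6-dihydroxybenzoic acid. Commercial 2,4,6-trihydroxybenzoic acid monohydrate is assumed to be dried in vacuo without heating before use.

Step 1
Reactants: 1 (R)-oct-1-yn-3-ol; 2 7-bromohept-1-ene
Product: 4 (6R)-pentadec-14-en-7-yn-6-ol, via dilithium alkynide alkoxide 3 (not isolated)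
Conditions: n-BuLi (2.1 equiv), THF/DMPU, −78 → −20 °C; then 2 (1.1 equiv), −20 °C → rt; aq NH4Cl
Reagents that add atoms: none
Why: Double deprotonation gives a C,O-dianion whose acetylide carbon is far more nucleophilic than the alkoxide, so SN2 alkylation of the primary bromide (acetylide alkylation) occurs at carbon and the carbinol stereocentre is not touched.

Step 2
Reactants: 4 (6R)-pentadec-14-en-7-yn-6-ol
Product: 5 (6R,7Z)-pentadeca-7,14-dien-6-ol
Conditions: H2 (1 atm), Lindlar catalyst (Pd/CaCO3, Pb-poisoned), quinoline, EtOAc/hexane, rt, stopped after 1.0 equiv H2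
Reagents that add atoms: none
Why: Lindlar semi-hydrogenation adds H2 syn to the strongly adsorbed alkyne and so sets the Z-olefin, while the more weakly adsorbed terminal vinyl group should be spared on the quinoline-poisoned catalyst when uptake is stopped at one equivalent.

Step 3
Reactants: 5 (6R,7Z)-pentadeca-7,14-dien-6-ol
Product: 6 (6R,7Z)-pentadeca-7,14-dien-6-yl acetate
Conditions: Ac2O, pyridine, DMAP (cat.), CH2Cl2, 0 °C → rt
Reagents that add atoms: acetic anhydride, CC(=O)OC(C)=O
Why: DMAP-catalysed O-acetylation of the secondary allylic alcohol does not break the C–O bond, so the R configuration is retained.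

Step 4
Reactants: 7 2,4,6-trihydroxybenzoic acid
Product: 8 2-(trimethylsilyl)ethyl 2,4,6-trihydroxybenzoate
Conditions: 2-(trimethylsilyl)ethanol (1.1 equiv), PPh3, DIAD, THF, 0 °C → rt
Reagents that add atoms: 2-(trimethylsilyl)ethanol, C[Si](C)(C)CCO
Why: In this Mitsunobu esterification the strongly acidic carboxylic acid is the pronucleophile that is deprotonated first and attacks the primary alkoxyphosphonium ion, so the less acidic phenols should stay free and no heating (decarboxylation) is needed.

Step 5
Reactants: 8 2-(trimethylsilyl)ethyl 2,4,6-trihydroxybenzoate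
Product: 9 2-(trimethylsilyl)ethyl 2-hydroxy-4,6-bis(triisopropylsilyloxy)benzoate
Conditions: TIPSCl (2.2 equiv), imidazole, DMF, 0 °C → rt
Reagents that add atoms: chlorotriisopropylsilane, CC(C)[Si](Cl)(C(C)C)C(C)C
Why: Regioselective phenol silylation takes the unchelated 4-OH and one of the two equivalent ortho OH groups, whereas the last hydroxyl is locked in a hydrogen bond to the ester carbonyl and is too hindered for a third bulky TIPS group.

Step 6
Reactants: 9 2-(trimethylsilyl)ethyl 2-hydroxy-4,6-bis(triisopropylsilyloxy)benzoate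
Product: 10 2-(trimethylsilyl)ethyl 2,4-bis(triisopropylsilyloxy)-6-(trifluoromethanesulfonyloxy)benzoate
Conditions: Tf2O (1.2 equiv), pyridine, CH2Cl2, −20 → 0 °C
Reagents that add atoms: trifluoromethanesulfonic anhydride, O=S(=O)(OS(=O)(=O)C(F)(F)F)C(F)(F)F
Why: O-sulfonylation of the remaining chelated phenol with Tf2O/pyridine (aryl triflate formation) leaves the silyl ethers and the ester untouched.

Step 7
Reactants: 6 (6R,7Z)-pentadeca-7,14-dien-6-yl acetate; 10 2-(trimethylsilyl)ethyl 2,4-bis(triisopropylsilyloxy)-6-(trifluoromethanesulfonyloxy)benzoate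
Product: 12 2-(trimethylsilyl)ethyl 2-[(8Z,10R)-10-acetoxypentadec-8-en-1-yl]-4,6-bis(triisopropylsilyloxy)benzoate, via B-alkyl-9-BBN adduct 11 (not isolated)
Conditions: 9-BBN (0.5 M in THF, 1.2 equiv to 6), THF, 0 °C → rt; then 10 (0.8 equiv), Pd(dppf)Cl2·CH2Cl2 (5 mol %), AsPh3 (5 mol %), 3 M aq K3PO4 (3 equiv), THF/DMF, rt → 45 °C
Reagents that add atoms: none
Why: 9-BBN adds anti-Markovnikov to the monosubstituted C14=C15 double bond of 6 to give the primary alkylborane 11; Pd(0) then inserts into the C–OTf bond of 10 (activated by the ortho ester), base converts 11 into a borate that transfers its primary alkyl group to palladium, and reductive elimination from the dppf complex forms the benzylic C1′–C6(aryl) bond. The closest known reaction type is the B-alkyl Suzuki–Miyaura coupling of B-alkyl-9-BBN reagents with aryl triflates. No ring is closed and no stereocentre is created; the (R)-acetoxy centre and the Z-olefin are only carried through. The step needs chemoselective hydroboration, which the strong preference of bulky 9-BBN for a terminal vinyl group over a Z-1,2-disubstituted olefin (here also shielded and deactivated by the allylic acetoxy group) should secure. It also needs oxidative addition at the aryl triflate to outrun ionisation of the allylic acetate, which is expected because a secondary Z-1,3-dialkyl allyl acetate forms a π-allyl complex only slowly (A1,3 strain) whereas the electron-poor ortho-acyl aryl triflate reacts readily at rt to 45 °C. The wide bite angle of dppf favours reductive elimination over β-hydride elimination of the alkylpalladium intermediate.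

Step 8
Reactants: 12 2-(trimethylsilyl)ethyl 2-[(8Z,10R)-10-acetoxypentadec-8-en-1-yl]-4,6-bis(triisopropylsilyloxy)benzoate
Product: 13 2-[(8Z,10R)-10-acetoxypentadec-8-en-1-yl]-4,6-dihydroxybenzoic acid
Conditions: TBAF (4 equiv), AcOH (4 equiv), THF, 0 °C → rt; cold pH 3 citrate buffer work-up
Reagents that add atoms: none
Why: Fluoride attacks silicon, so the aryl TIPS ethers give the phenols and the 2-(trimethylsilyl)ethyl ester fragments by β-elimination to ethene, Me3SiF and the carboxylate, while acetic acid buffering keeps the medium non-basic so that the secondary acetate, the Z-olefin and the decarboxylation-prone acid should survive.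

Compound list
1 | (R)-oct-1-yn-3-ol | CCCCC[C@H](C#C)O | starting material
2 | 7-bromohept-1-ene | C=CCCCCCBr | starting material
3 | dilithium (R)-oct-1-yn-1-id-3-olate (C,O-dianion of 1) | CCCCC[C@H](C#C[Li])O[Li] | intermediate
4 | (6R)-pentadec-14-en-7-yn-6-ol | CCCCC[C@H](C#CCCCCCC=C)O | intermediate
5 | (6R,7Z)-pentadeca-7,14-dien-6-ol | CCCCC[C@H](/C=C\CCCCCC=C)O | intermediate
6 | (6R,7Z)-pentadeca-7,14-dien-6-yl acetate | CCCCC[C@H](/C=C\CCCCCC=C)OC(C)=O | intermediate
7 | 2,4,6-trihydroxybenzoic acid | O=C(O)c1c(O)cc(O)cc1O | starting material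
8 | 2-(trimethylsilyl)ethyl 2,4,6-trihydroxybenzoate | C[Si](C)(C)CCOC(=O)c1c(O)cc(O)cc1O | intermediate
9 | 2-(trimethylsilyl)ethyl 2-hydroxy-4,6-bis(triisopropylsilyloxy)benzoate | C[Si](C)(C)CCOC(=O)c1c(O)cc(O[Si](C(C)C)(C(C)C)C(C)C)cc1O[Si](C(C)C)(C(C)C)C(C)C | intermediate
10 | 2-(trimethylsilyl)ethyl 2,4-bis(triisopropylsilyloxy)-6-(trifluoromethanesulfonyloxy)benzoate | C[Si](C)(C)CCOC(=O)c1c(OS(=O)(=O)C(F)(F)F)cc(O[Si](C(C)C)(C(C)C)C(C)C)cc1O[Si](C(C)C)(C(C)C)C(C)C | intermediate
11 | (6R,7Z)-15-(9-borabicyclo[3.3.1]nonan-9-yl)pentadec-7-en-6-yl acetate | CCCCC[C@H](/C=C\CCCCCCCB1C2CCCC1CCC2)OC(C)=O | intermediate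
12 | 2-(trimethylsilyl)ethyl 2-[(8Z,10R)-10-acetoxypentadec-8-en-1-yl]-4,6-bis(triisopropylsilyloxy)benzoate | CCCCC[C@H](/C=C\CCCCCCCc1cc(O[Si](C(C)C)(C(C)C)C(C)C)cc(O[Si](C(C)C)(C(C)C)C(C)C)c1C(=O)OCC[Si](C)(C)C)OC(C)=O | intermediate
13 | 2-[(8Z,10R)-10-acetoxypentadec-8-en-1-yl]-4,6-dihydroxybenzoic acid | CCCCC[C@H](/C=C\CCCCCCCc1cc(O)cc(O)c1C(=O)O)OC(C)=O | target

Total step count: 8. Longest linear sequence: 5 steps (1, 2, 3, 7, 8 or 4, 5, 6, 7, 8).

Steps most likely to fail

Step 7. Under Pd(0) and aqueous base the secondary allylic acetate may be ionised to a π-allylpalladium species (loss or 1,3-shift of the acetoxy group, scrambling of the stereocentre, elimination to a diene) or be saponified before the triflate has coupled. The fallback sets out from 5 and postpones the acetylation. Silylation (TESCl, imidazole, CH2Cl2) would give triethyl{[(6R,7Z)-pentadeca-7,14-dien-6-yl]oxy}silane F1. Hydroboration with 9-BBN would give 9-[(8Z,10R)-10-(triethylsilyloxy)pentadec-8-en-1-yl]-9-borabicyclo[3.3.1]nonane F2, which would be coupled in the same flask with 10 under the conditions of step 7 to 2-(trimethylsilyl)ethyl 2-[(8Z,10R)-10-(triethylsilyloxy)pentadec-8-en-1-yl]-4,6-bis(triisopropylsilyloxy)benzoate F3; a silyl ether cannot ionise and is stable to the base. PPTS in MeOH/CH2Cl2 at 0 °C should remove only the alkyl TES group (aryl TIPS ethers and the ester are stable to mild acid) and give 2-(trimethylsilyl)ethyl 2-[(8Z,10R)-10-hydroxypentadec-8-en-1-yl]-4,6-bis(triisopropylsilyloxy)benzoate F4. Acetylation (Ac2O, pyridine, DMAP) comes back to the route at 12.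

Step 2. Hydrogenation or palladium hydride migration of the terminal vinyl group may compete with the semi-reduction of the alkyne (over-reduction, double-bond isomerisation). The fallback sets out from 4 and uses up the vinyl group before any hydrogenation. Silylation (TESCl, imidazole) would give triethyl{[(6R)-pentadec-14-en-7-yn-6-yl]oxy}silane F5. 9-BBN, which adds to a terminal alkene much faster than to a hindered internal alkyne, would give 9-[(10R)-10-(triethylsilyloxy)pentadec-8-yn-1-yl]-9-borabicyclo[3.3.1]nonane F6, which would be coupled with 10 as in step 7 to 2-(trimethylsilyl)ethyl 2-[(10R)-10-(triethylsilyloxy)pentadec-8-yn-1-yl]-4,6-bis(triisopropylsilyloxy)benzoate F7. Lindlar semi-hydrogenation, now with no other olefin present, would give 2-(trimethylsilyl)ethyl 2-[(8Z,10R)-10-(triethylsilyloxy)pentadec-8-en-1-yl]-4,6-bis(triisopropylsilyloxy)benzoate F3. Removal of the TES group (PPTS, MeOH) to 2-(trimethylsilyl)ethyl 2-[(8Z,10R)-10-hydroxypentadec-8-en-1-yl]-4,6-bis(triisopropylsilyloxy)benzoate F4 and acetylation come back to the route at 12.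

Step 4. O-Alkylation of the phenols may compete with esterification of the weakly nucleophilic, doubly hydrogen-bonded carboxylate, and the acid may decarboxylate if the reaction has to be forced. The fallback sets out from 7 and makes the ester by acyl transfer instead of carboxylate alkylation. Acetone, trifluoroacetic anhydride and trifluoroacetic acid (0 °C → rt) would give the acetonide 5,7-dihydroxy-2,2-dimethyl-4H-1,3-benzodioxin-4-one F8. Opening of this activated cyclic ester with excess 2-(trimethylsilyl)ethanol and Cs2CO3 or NaH in THF (rt → 60 °C), followed by mild acidification, comes back to the route at 8.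

Further compounds
F1 | step 7 | triethyl{[(6R,7Z)-pentadeca-7,14-dien-6-yl]oxy}silane | CCCCC[C@H](/C=C\CCCCCC=C)O[Si](CC)(CC)CC
F2 | step 7 | 9-[(8Z,10R)-10-(triethylsilyloxy)pentadec-8-en-1-yl]-9-borabicyclo[3.3.1]nonane | CCCCC[C@H](/C=C\CCCCCCCB1C2CCCC1CCC2)O[Si](CC)(CC)CC
F3 | step 7 | 2-(trimethylsilyl)ethyl 2-[(8Z,10R)-10-(triethylsilyloxy)pentadec-8-en-1-yl]-4,6-bis(triisopropylsilyloxy)benzoate | CCCCC[C@H](/C=C\CCCCCCCc1cc(O[Si](C(C)C)(C(C)C)C(C)C)cc(O[Si](C(C)C)(C(C)C)C(C)C)c1C(=O)OCC[Si](C)(C)C)O[Si](CC)(CC)CC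
F4 | step 7 | 2-(trimethylsilyl)ethyl 2-[(8Z,10R)-10-hydroxypentadec-8-en-1-yl]-4,6-bis(triisopropylsilyloxy)benzoate | CCCCC[C@H](/C=C\CCCCCCCc1cc(O[Si](C(C)C)(C(C)C)C(C)C)cc(O[Si](C(C)C)(C(C)C)C(C)C)c1C(=O)OCC[Si](C)(C)C)O
F5 | step 2 | triethyl{[(6R)-pentadec-14-en-7-yn-6-yl]oxy}silane | CCCCC[C@H](C#CCCCCCC=C)O[Si](CC)(CC)CC
F6 | step 2 | 9-[(10R)-10-(triethylsilyloxy)pentadec-8-yn-1-yl]-9-borabicyclo[3.3.1]nonane | CCCCC[C@H](C#CCCCCCCCB1C2CCCC1CCC2)O[Si](CC)(CC)CC
F7 | step 2 | 2-(trimethylsilyl)ethyl 2-[(10R)-10-(triethylsilyloxy)pentadec-8-yn-1-yl]-4,6-bis(triisopropylsilyloxy)benzoate | CCCCC[C@H](C#CCCCCCCCc1cc(O[Si](C(C)C)(C(C)C)C(C)C)cc(O[Si](C(C)C)(C(C)C)C(C)C)c1C(=O)OCC[Si](C)(C)C)O[Si](CC)(CC)CC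
F8 | step 4 | 5,7-dihydroxy-2,2-dimethyl-4H-1,3-benzodioxin-4-one | CC1(C)OC(=O)c2c(O)cc(O)cc2O1
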